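**Assumption:** xanthogalenol has no stereocentres, so "single enantiomer" does not apply; the only stereochemical element is the E-enone, which the route sets in the last step.

## Retrosynthetic overview

1. The ArC(=O)–CH= bond is cut to an aldehyde C–H plus a terminal alkyne: Rh-catalysed, OH-chelation-assisted hydroacylation of 4-ethynylphenol by 2,6-dihydroxy-4-methoxy-3-prenylbenzaldehyde. This replaces the usual Claisen–Schmidt condensation, needs no protecting groups, and gives the E-alkene by syn H–Rh addition.
2. The prenyl group comes from an aromatic Claisen rearrangement of an aryl 1,1-dimethylallyl ether; the only free ortho position fixes the 3-prenyl regiochemistry.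
3. The ether comes from Pd-catalysed O-tert-prenylation of symmetric 2,6-dihydroxy-4-methoxybenzaldehyde, itself made by chelation-directed bis-demethylation of 2,4,6-trimethoxybenzaldehyde.
4. No rings are formed. Both benzene rings are purchased (A ring as 2,4,6-trimethoxybenzaldehyde, B ring as 4-ethynylphenol); the order is A-ring oxygenation pattern, then prenyl, then A/B union.

## Route

**Step 1**
Reactants: 1, 2,4,6-trimethoxybenzaldehyde
Product: 2, 2,6-dihydroxy-4-methoxybenzaldehyde
Conditions: AlCl3 (5 equiv), CH2Cl2, 0 °C → reflux; then 1 M HCl
Reagents that add atoms: none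
Why: Chelation-directed Lewis-acid O-demethylation: aluminium bound to the formyl oxygen activates only the two flanking ortho methyl ethers for chloride attack, so the non-chelated para OMe survives.

**Step 2**
Reactants: 3, 2-methylbut-3-en-2-ol
Product: 4, tert-butyl (2-methylbut-3-en-2-yl) carbonate
Conditions: n-BuLi, THF, −78 → 0 °C; then Boc2O, 0 °C → rt
Reagents that add atoms: di-tert-butyl dicarbonate, CC(C)(C)OC(=O)OC(=O)OC(C)(C)C
Why: Simple O-acylation of the lithium tertiary alkoxide by Boc2O gives the mixed carbonate (loss of t-BuOLi/CO2).

**Step 3**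
Reactants: 2, 2,6-dihydroxy-4-methoxybenzaldehyde; 4, tert-butyl (2-methylbut-3-en-2-yl) carbonate (1.15 equiv)
Product: 5, 2-hydroxy-4-methoxy-6-[(2-methylbut-3-en-2-yl)oxy]benzaldehyde (mono aryl 1,1-dimethylallyl ether)
Conditions: Pd(PPh3)4 (5 mol %), THF, 0 °C, quench at full conversion of 2
Reagents that add atoms: none beyond reactant 4, which supplies the C5H9 unit (C=CC(C)(C)OC(=O)OC(C)(C)C; CO2 and t-BuOH are lost)
Why: Decarboxylative Tsuji–Trost O-allylation: the released tert-butoxide deprotonates the acidic salicyl OH and the phenoxide attacks the more substituted terminus of the 1,1-dimethyl-π-allyl-Pd cation (kinetic branched selectivity at low temperature); the two OH groups are equivalent, and the remaining chelated, hindered OH resists a second alkylation.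

**Step 4**
Reactants: 5, 2-hydroxy-4-methoxy-6-[(2-methylbut-3-en-2-yl)oxy]benzaldehyde
Product: 6, 2,6-dihydroxy-4-methoxy-3-(3-methylbut-2-en-1-yl)benzaldehyde
Conditions: Eu(fod)3 (10 mol %), CHCl3, 60 °C
Reagents that add atoms: none
Why: Eu(III)-accelerated aromatic Claisen [3,3] rearrangement: the allyl unit inverts to a normal prenyl group at the only H-bearing ortho carbon (the other ortho carbon carries CHO), and tautomerisation restores the phenol.

**Step 5**
Reactants: 6, 2,6-dihydroxy-4-methoxy-3-(3-methylbut-2-en-1-yl)benzaldehyde; 7, 4-ethynylphenol (1.5 equiv, freshly purified, added slowly)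
Product: 8, xanthogalenol, (E)-1-[2,6-dihydroxy-4-methoxy-3-(3-methylbut-2-en-1-yl)phenyl]-3-(4-hydroxyphenyl)prop-2-en-1-one
Conditions: [Rh(cod)Cl]2 (2.5 mol %), dppf (5 mol %), Na2CO3 (10 mol %), PhMe, 70 °C, Ar; pH 5 buffer work-up, no base or prolonged heating
Reagents that add atoms: none (all atoms of 7 are incorporated; 100 % atom economy)
Why: Proposed new method: this pairing (an unprotected 2,6-dihydroxybenzaldehyde with a terminal phenolic arylalkyne, linear-selective) is an untested extension of the known Rh(I)-catalysed, phenoxide-chelation-assisted intermolecular hydroacylation of alkynes by salicylaldehydes; the Rh-phenoxide of 6 undergoes formyl C–H oxidative addition to a five-membered acyl-Rh(III)-hydride chelate (chelation suppresses decarbonylation), syn H–Rh addition across the alkyne places Rh on the less hindered terminal carbon, and C–C reductive elimination gives the linear E-enone, while the trisubstituted prenyl alkene does not insert.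

## Compound list

1 | 2,4,6-trimethoxybenzaldehyde | COc1cc(OC)c(C=O)c(OC)c1 | starting material
2 | 2,6-dihydroxy-4-methoxybenzaldehyde | COc1cc(O)c(C=O)c(O)c1 | intermediate
3 | 2-methylbut-3-en-2-ol | C=CC(C)(C)O | starting material
4 | tert-butyl (2-methylbut-3-en-2-yl) carbonate | C=CC(C)(C)OC(=O)OC(C)(C)C | intermediate
5 | 2-hydroxy-4-methoxy-6-[(2-methylbut-3-en-2-yl)oxy]benzaldehyde | COc1cc(O)c(C=O)c(OC(C)(C)C=C)c1 | intermediate
6 | 2,6-dihydroxy-4-methoxy-3-(3-methylbut-2-en-1-yl)benzaldehyde | COc1cc(O)c(C=O)c(O)c1CC=C(C)C | intermediate
7 | 4-ethynylphenol | C#Cc1ccc(O)cc1 | starting material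
8 | xanthogalenol | COc1cc(O)c(C(=O)/C=C/c2ccc(O)cc2)c(O)c1CC=C(C)C | target

## Summary

Total steps: 5. Longest linear sequence: 4 (1 → 2 → 5 → 6 → 8).

Steps most likely to fail, with fallbacks:

1. **Step 5 (hydroacylation).** Risks are the branched 1,1-disubstituted enone regioisomer, Rh-mediated alkyne oligomerisation, and chalcone → flavanone cyclisation of the 2',6'-dihydroxychalcone under heat or base. Fallback: a stepwise formal hydroacylation. Bis-MOM-protect 6, add the lithium acetylide of MOM-protected 4-ethynylphenol to the aldehyde, redox-isomerise the 1,3-diarylpropargylic alcohol to the E-enone (base- or Ru-catalysed), then remove MOM with HCl/MeOH.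

2. **Step 3 (Pd O-tert-prenylation).** Risks are linear O-prenyl ether, bis-ether or C-allylation on the hindered, chelated phenol. Fallback: O-allylate 2 (allyl bromide, K2CO3), run a thermal Claisen to the 3-allyl aldehyde (same single free ortho position), then convert allyl to prenyl by olefin cross-metathesis with 2-methylbut-2-ene (Grubbs II).

3. **Step 1 (double ortho-demethylation).** Risks are stalling at the mono-phenol or partial loss of the para OMe. Fallback: build up instead of cutting down. Mono-O-methylate commercial 2,4,6-trihydroxybenzaldehyde at its non-chelated, most acidic 4-OH (Me2SO4 1.0 equiv, K2CO3, acetone) to reach 2.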